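(The runs are calculated for an exercise; noise was put on by code.)

A small charge, birch at 0.10 M of each hand, was where I started when you asked for a quick number and offered the hunch that the two substrates trade hands fast. I followed one substrate molecule: each hour it has some chance of becoming product, and that chance differs by hand.

| flask | left-handed substrate | right-handed substrate | gas | remark | time |
|---|---|---|---|---|---|
| birch | 0.10 M | 0.10 M | 7.4 mM (held) | run made earlier |  |
| ash | 0.40 M | 0.40 M | 7.4 mM (held) | run made earlier |  |
| flask | 0.20 M | 0.20 M | 7.4 mM (held) |  | 30 h |

| run | time / h | left-handed product / % | right-handed product / % | left-handed substrate / % |
|---|---|---|---|---|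
| birch | 3.00 | 0 | 1 | 46 |
| birch | 6.00 | 4 | 2 | 41 |
| birch | 15.0 | 11 | 10 | 33 |
| birch | 40.0 | 29 | 16 | 15 |
| ash | 10.0 | 4 | 3 | 43 |
| ash | 20.0 | 8 | 3 | 39 |
| ash | 25.0 | 13 | 6 | 37 |
| ash | 40.0 | 24 | 10 | 27 |

(each reading ± 2 percentage points)

- partner is single-handed; left-handed substrate and right-handed substrate are mirror images of each other, charged as a racemate, each of them at the stated concentration
- the earlier runs were read with a standard deviation of 2 percentage points
- at the start none of the gas is in solution
- an excess is the difference of the two amounts in percent of their sum
- an excess is below zero if the other one leads
- the handed part of partner does not stay in what it makes, so the products of the two hands are mirror images too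

1. left-handed product and right-handed product together, in percent of the left-handed substrate and right-handed substrate charged together, at 30 h
2. excess of left-handed product over right-handed product in the product at 30 h
3. whether the exchange between left-handed substrate and right-handed substrate keeps pace with the reaction: how far the product's excess at 30 h gets from its value without exchange to its value with instant exchange (above 80% keeps pace, below 20% hardly takes part, else lags behind)

If the hands do not trade, each decays on its own, and the ratio of the logarithms of the two remaining fractions gives the ratio of the chances. Taking each remainder from its product, with each hand charged at half, birch at 40.0 h gave 2.25 and ash gave 2.93. I carried their mean, 2.59, as the selectivity factor: a left-handed molecule's chance per hour of becoming product over a right-handed one's. It is a reading, and the gap between the two values shows its scatter.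

Your hunch would feed the left-handed side from the right, so left-handed substrate plus left-handed product would climb past half of the charge. At 40.0 h birch held 44.0% and ash 51.0%, with 2 percentage points on each of the two readings in a sum, so neither run stood clear above half and I answered "hardly takes part".

The flask's 0.20 M lies between the two charges, so I took the mean right-handed remainder, 74.0% of its own charge, and scaled it as a single decay to 30 h, which gave 79.8%. Raising that to the power s gave a left-handed remainder of 55.7%. That made 32.2% product at an excess of 37.3%, where instant exchange would give 44.3%.

The forecast, from the same runs, put the yield a little lower than mine at 31%, with an excess of 37% and the answer hardly takes part, on the ground that “there is no sign of exchange”.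

The flask gave 29.7% of product at an excess of 34.4%, and the exchange hardly takes part.

    partner → decomposed reagent (k = 7.92 × 10⁻⁴ min⁻¹)
    right-handed substrate ⇌ achiral form (K = 0.124, k = 2.13 × 10⁻⁴ min⁻¹)
    left-handed substrate ⇌ achiral form (K = 0.124, k = 2.13 × 10⁻⁴ min⁻¹)
    gas ⇌ partner, rate k4*(csat - [partner]) (kL = 0.0241 min⁻¹)
    partner + right-handed substrate → right-handed product (k = 0.0290 L mol⁻¹ min⁻¹)
    partner + left-handed substrate → left-handed product (k = 0.0674 L mol⁻¹ min⁻¹)

The excess got 9.7% of the way from its value without exchange to its value with instant exchange. I then put s to use on the flask at 30.0 h: from its 19.9% of left-handed product, s called for 8.90% of right-handed product, and the flask held 9.75%.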